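Open a ledger on the partner before asking about any rate.

| setting | Sunday's | Thursday's | Wednesday's | Saturday's | maple | oak | birch | cedar |
|---|---|---|---|---|---|---|---|---|
| substrate | 0.019 M | 0.019 M | 0.019 M | 0.038 M | 0.019 M | 0.019 M | 0.019 M | 0.019 M (fed, over 80 min) |
| partner | 1.8 equiv | 2.5 equiv | 4 equiv | 1.8 equiv | 1.80 equiv | 1.80 equiv (in portions, 5, over 80 min) | 1.80 equiv (fed, over 80 min) | 1.80 equiv |
| catalyst | 0.25 mol% | 0.25 mol% | 0.25 mol% | 0.25 mol% | 0.25 mol% | 0.25 mol% | 0.25 mol% | 0.25 mol% |
| remark | run made earlier | run made earlier | run made earlier | run made earlier | everything together at the start | first portion at the start, last at 80 min | all else is in the flask from the start; the feed brings no volume worth counting | all else is in the flask from the start; the feed brings no volume worth counting |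
| time |  |  |  |  | 3.0 h | 3.0 h | 3.0 h | 3.0 h |

Sunday's run (percent of the substrate charged)

| time / min | target / % |
|---|---|
| 25.0 | 9.9 |
| 50.0 | 2.6 |
| 80.0 | 1.7 |
| 120 | 0 |

Thursday's run (percent of the substrate charged)

| time / h | target / % |
|---|---|
| 0.833 | 0.7 |
| 2.00 | 0.2 |
| 2.50 | 0 |
| 4.00 | 0 |

Wednesday's run (percent of the substrate charged)

| time / h | target / % |
|---|---|
| 0.250 | 1.3 |
| 0.667 | 0.5 |
| 1.50 | 0 |
| 4.00 | 0.2 |

Saturday's run (percent of the substrate charged)

| time / h | target / % |
|---|---|
| 0.250 | 1.1 |
| 0.667 | 0.1 |
| 1.50 | 0 |
| 4.00 | 0.7 |

(scatter of a reading: 0.5 percentage points)

- percentages count the substrate that a species holds: one homo dimer counts as two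
- what was read earlier has a scatter of 0.5 percentage points, one standard deviation
- on the list of suspects stand: substrate + partner + catalyst -> target + catalyst; partner + catalyst + target -> catalyst + over-reaction product; 2 substrate -> homo dimer

- which flask leads in amount of target, in percent of the substrate charged ("all alike" within 1.5 percentage points) (maple / oak / birch / cedar / all alike)
- how much target is there at the end, in percent of the substrate charged: maple
- how much target is there at the end, in percent of the substrate charged: oak
- how much target is there at the end, in percent of the substrate charged: birch
- how much target is there at the end, in percent of the substrate charged: cedar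

Per substrate charged we hold 1.80 equiv of partner, and we enter what each path costs. A substrate that becomes target costs one partner. A target that becomes over-reaction product costs a second. A substrate that goes to homo dimer costs none, but it also leaves the books as a possible target.

Let d be the share of substrate in dimer. Suppose the partner is the limiting reagent and is spent to the last. Then the books close with target equal to 2 times the difference between 10.0% and d. We call that value the break-even dimer share: the dimer share at which partner and target end together. Above it, partner outlasts target, and target can fall to nothing. Below it, partner goes first, and target stays, with a ceiling of 20.0% at d equal to zero.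

Now the readings. Sunday's run, charged as maple is, reads 0% of target at 120 min, with a scatter of 0.5 percentage points. The books give a target of about zero, within that scatter, only at a dimer share of about break-even or above, so that is how we read Sunday's run, and we expect maple to hold no target at 3.0 h.

Oak and birch hold partner back while the whole substrate is in the flask from the start, so we expect their dimer share above break-even too. Cedar is the opposite case. If dimer runs as written, its rate goes with [substrate] squared, and feeding substrate keeps [substrate] low. We therefore expect cedar to lead, below the ceiling by 2 points for each point of dimer.

The forecast named cedar, with 0.2%, 0.3%, 0.3% and 14% for maple, oak, birch and cedar, and said: “Feeding substrate (cedar) keeps substrate low, so dimer is only a few percent”.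

The flasks give 0% in maple, 0% in oak, 0% in birch and 19.0% in cedar, so cedar leads.

    substrate + partner + catalyst → target + catalyst, rate k1*[substrate]*[partner]*[catalyst]/(1 + ([substrate]/sat1)) (0.411 mM, k = 53600 M⁻² s⁻¹)
    partner + catalyst + target → catalyst + over-reaction product (k = 2290 M⁻² s⁻¹)
    2 substrate → homo dimer (k = 0.0817 M⁻¹ s⁻¹)

At 0.0506 h in birch, substrate goes to dimer 20 times as fast as to target, and birch ends with 72.0% dimer, above break-even. In cedar, mean [substrate] over the first 80 min is 2.28 × 10⁻⁴ M against a charge of 0.019 M, and dimer ends at 0.777%, below break-even. The ledger then gives cedar 18.4% of target once partner is down to 0%, and cedar holds 18.4% at 30.0 h. The neighbour flask, like birch but with 0.0047 M of substrate, keeps its equivalents, so break-even stays 10.0%. It ends at 3.00 h with 60.0% dimer, above break-even, 62% of its partner left and 12.3% target.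

(The data are calculated for substances that don't exist, noise included.)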